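**Plan**

- Retrosynthesis: the C3'–OH is traced back to a C3'–H (cut C3'–O), the silicon bridge to a di-tert-butylsilanol hung on O–C2' (cut Si–O), the ester at its O–C1 bond to a salicylate and a C17 alcohol, and the chain at C12–C13.
- Forward: the chain is joined first by a Li2CuCl4-catalysed Grignard coupling, then esterified, then the silanol is attached to the phenol. The only ring, a temporary five-membered 1,3,2-dioxasilole fused to the arene, closes during the C–H oxygenation and is opened again by fluoride.
- Enabling feature: the C3' hydroxyl is ortho to the C2' oxygen, and the other ortho position of that oxygen, C1', already carries the ester carbon. A directing group tethered to O–C2' can therefore reach only the C3'–H bond.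
- Stereochemistry: the single stereocentre, C14 (S), is bought in (S)-1-bromo-2-methylbutane (1) and is never a reacting centre.

Key step: step 4

Remark: 1 is taken as the commercial single enantiomer (the bromide of the fusel-oil alcohol (S)-2-methylbutan-1-ol); ring atoms are numbered C1' (ester-bearing) to C6' and chain atoms C1 (OCH2) to C16.

**Route**

Step 1
Reactants: 1 (S)-1-bromo-2-methylbutane; 2 12-bromododecan-1-ol
Product: 5 (S)-14-methylhexadecan-1-ol, via (S)-2-methylbutylmagnesium bromide 3 (not isolated), via chloromagnesium 12-bromododecan-1-olate 4 (not isolated)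
Conditions: 1 (1.6 equiv), Mg, THF, 45 °C; 2, MeMgCl (1.0 equiv), THF, 0 °C; then Li2CuCl4 (3 mol %), THF, −20 °C → rt; aq. NH4Cl
Reagents that add atoms: none
Why: Li2CuCl4-catalysed (Kochi-type) sp3–sp3 cross-coupling of a primary alkylmagnesium bromide with an unhindered primary alkyl bromide is reliable, the pre-formed chloromagnesium alkoxide is a spectator that saves a protecting group, and the C14 stereocentre, one carbon away from the carbon–magnesium bond, should pass through unchanged from 1.

Step 2
Reactants: 5 (S)-14-methylhexadecan-1-ol; 6 salicylic acid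
Product: 7 (S)-14-methylhexadecyl 2-hydroxybenzoate
Conditions: PPh3, DIAD, THF, 0 °C → rt
Reagents that add atoms: none
Why: In this Mitsunobu esterification the carboxylic acid (pKa about 3) is the only pronucleophile acidic enough to be engaged, so the hydrogen-bonded phenol should stay free while the carboxylate displaces the activated primary C1 oxygen in an SN2 step far from the stereocentre.

Step 3
Reactants: 7 (S)-14-methylhexadecyl 2-hydroxybenzoate
Product: 9 (S)-14-methylhexadecyl 2-{[di-tert-butyl(hydroxy)silyl]oxy}benzoate, via aryloxysilyl triflate 8 (not isolated)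
Conditions: t-Bu2Si(OTf)2 (1.5 equiv), 2,6-lutidine, CH2Cl2, −40 → 0 °C (7 added last); then H2O, THF, rt
Reagents that add atoms: di-tert-butylsilyl bis(trifluoromethanesulfonate), CC(C)(C)[Si](OS(=O)(=O)C(F)(F)F)(OS(=O)(=O)C(F)(F)F)C(C)(C)C; water, O
Why: Silylation of a phenol with a silyl triflate and a hindered pyridine base is fast even for the hydrogen-bonded salicylate hydroxyl, the two tert-butyl groups should keep a second phenol from displacing the remaining triflate, and hydrolysis of that Si–OTf bond gives a silanol too hindered to condense to a disiloxane.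

Step 4
Reactants: 9 (S)-14-methylhexadecyl 2-{[di-tert-butyl(hydroxy)silyl]oxy}benzoate
Product: 11 (S)-14-methylhexadecyl 2,2-di-tert-butyl-1,3,2-benzodioxasilole-4-carboxylate, via 3-acetoxy silanol 10 (not isolated)
Conditions: Pd(OCOtBu)2 (10 mol %), PhI(OAc)2 (2 equiv), PhMe, 100 °C
Reagents that add atoms: (diacetoxyiodo)benzene, CC(=O)OI(OC(C)=O)c1ccccc1
Why: The silanol binds divalent palladium as a silanolate and delivers it to the C3'–H bond through a six-membered palladacycle (pivalate-assisted concerted metalation–deprotonation); PhI(OAc)2 then oxidises the palladacycle to tetravalent palladium, and C–OAc reductive elimination gives the C3' acetate 10 and returns divalent palladium. Acyl transfer from that acetate to the neighbouring silanol oxygen should free the C3' phenol, which displaces acetate at silicon, so the five-membered 1,3,2-dioxasilole closes in a 5-exo sense by intramolecular substitution at silicon with loss of acetic acid, masking the oxidation-prone catechol as it forms and removing the directing group so that no second oxygenation can follow. The closest known reaction type is the silanol-directed, palladium-catalysed ortho C–H oxygenation of phenols to silylene-bridged catechols. No stereocentre is created, and the saturated chain with its remote C14 centre offers the catalyst no reactive site. The step needs site selectivity, and the tether secures it: only the two positions ortho to O–C2' are within reach, C1' is substituted, and the ester is too weak a ligand to steer palladium to C6'.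

Step 5
Reactants: 11 (S)-14-methylhexadecyl 2,2-di-tert-butyl-1,3,2-benzodioxasilole-4-carboxylate
Product: 12 gentiside C, (S)-14-methylhexadecyl 2,3-dihydroxybenzoate
Conditions: Bu4NF (TBAF, 2.2 equiv), AcOH (2.2 equiv), THF, 0 °C, Ar; pH 5 work-up
Reagents that add atoms: none
Why: In this fluoride-mediated desilylation, fluoride should attack the strained, doubly aryloxy-substituted silicon twice to release the catechol and t-Bu2SiF2, while the acetic acid buffer keeps the catechol protonated against air oxidation and spares the ester.

**Compound list**

1 | (S)-1-bromo-2-methylbutane | CC[C@H](C)CBr | starting material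
2 | 12-bromododecan-1-ol | OCCCCCCCCCCCCBr | starting material
3 | (S)-2-methylbutylmagnesium bromide | CC[C@H](C)C[Mg]Br | intermediate
4 | chloromagnesium 12-bromododecan-1-olate | BrCCCCCCCCCCCCO[Mg]Cl | intermediate
5 | (S)-14-methylhexadecan-1-ol | CC[C@H](C)CCCCCCCCCCCCCO | intermediate
6 | salicylic acid | O=C(O)c1ccccc1O | starting material
7 | (S)-14-methylhexadecyl 2-hydroxybenzoate | CC[C@H](C)CCCCCCCCCCCCCOC(=O)c1ccccc1O | intermediate
8 | (S)-14-methylhexadecyl 2-{[di-tert-butyl(trifluoromethanesulfonyloxy)silyl]oxy}benzoate | CC[C@H](C)CCCCCCCCCCCCCOC(=O)c1ccccc1O[Si](OS(=O)(=O)C(F)(F)F)(C(C)(C)C)C(C)(C)C | intermediate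
9 | (S)-14-methylhexadecyl 2-{[di-tert-butyl(hydroxy)silyl]oxy}benzoate | CC[C@H](C)CCCCCCCCCCCCCOC(=O)c1ccccc1O[Si](O)(C(C)(C)C)C(C)(C)C | intermediate
10 | (S)-14-methylhexadecyl 3-acetoxy-2-{[di-tert-butyl(hydroxy)silyl]oxy}benzoate | CC[C@H](C)CCCCCCCCCCCCCOC(=O)c1cccc(OC(C)=O)c1O[Si](O)(C(C)(C)C)C(C)(C)C | intermediate
11 | (S)-14-methylhexadecyl 2,2-di-tert-butyl-1,3,2-benzodioxasilole-4-carboxylate | CC[C@H](C)CCCCCCCCCCCCCOC(=O)c1cccc2O[Si](C(C)(C)C)(C(C)(C)C)Oc12 | intermediate
12 | gentiside C, (S)-14-methylhexadecyl 2,3-dihydroxybenzoate | CC[C@H](C)CCCCCCCCCCCCCOC(=O)c1cccc(O)c1O | target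

**Summary and risks**

Total step count: 5. Longest linear sequence: 5 steps (1 → 5 → 7 → 9 → 11 → 12).

Steps most likely to fail:

1. Step 4. The C3'–H palladation may be outrun by loss of the tether (protodesilylation by the acetic acid released, or oxidation at silicon), because the ester at C1' lowers the electron density of the ring and its carbonyl can tie up the silanol or the palladium. The fallback sets out from 7 and returns to the route at 12. Magnesium-phenoxide-directed ortho-formylation (MgCl2, Et3N, paraformaldehyde, MeCN, reflux) can only occur at C3', the one free position ortho to the phenol, and should give (S)-14-methylhexadecyl 3-formyl-2-hydroxybenzoate F1. Dakin oxidation under acidic conditions (aq. H2O2, B(OH)3, cat. H2SO4, THF, rt) should then pass through the aryl formate (S)-14-methylhexadecyl 3-(formyloxy)-2-hydroxybenzoate F2, which hydrolyses in the flask to 12 without exposing the alkyl ester to base.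

2. Step 3. A second phenol may displace the remaining triflate (bis-aryloxysilane formation), or the silyl triflate may activate the neighbouring ester carbonyl so that the C17 alkoxy group is lost on quenching. The fallback sets out from 7 and returns at 9, replacing hydrolysis of a Si–OTf bond by oxidation of a Si–H bond. Silylation with t-Bu2SiHCl (imidazole, DMF, rt) should give (S)-14-methylhexadecyl 2-[(di-tert-butylsilyl)oxy]benzoate F3, a neutral hydrosilyl ether with no Lewis acidity. NBS in CH2Cl2 converts Si–H into Si–Br, giving (S)-14-methylhexadecyl 2-{[bromo(di-tert-butyl)silyl]oxy}benzoate F4, and aq. NaHCO3 hydrolyses it to 9.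

3. Step 1. The chloromagnesium alkoxide may aggregate or precipitate at low temperature, so the coupling stalls and the Grignard reagent is consumed by homocoupling. The fallback sets out from 2 and returns at 5, using a protected electrophile. Dihydropyran with PPTS in CH2Cl2 should give 2-[(12-bromododecyl)oxy]tetrahydro-2H-pyran F5. Coupling with 3 under Li2CuCl4 catalysis (THF, −20 °C → rt) gives 2-{[(S)-14-methylhexadecyl]oxy}tetrahydro-2H-pyran F6, and acid methanolysis (p-TsOH, MeOH, rt) releases 5.

**Further compounds**

F1 | step 4 | (S)-14-methylhexadecyl 3-formyl-2-hydroxybenzoate | CC[C@H](C)CCCCCCCCCCCCCOC(=O)c1cccc(C=O)c1O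
F2 | step 4 | (S)-14-methylhexadecyl 3-(formyloxy)-2-hydroxybenzoate | CC[C@H](C)CCCCCCCCCCCCCOC(=O)c1cccc(OC=O)c1O
F3 | step 3 | (S)-14-methylhexadecyl 2-[(di-tert-butylsilyl)oxy]benzoate | CC[C@H](C)CCCCCCCCCCCCCOC(=O)c1ccccc1O[SiH](C(C)(C)C)C(C)(C)C
F4 | step 3 | (S)-14-methylhexadecyl 2-{[bromo(di-tert-butyl)silyl]oxy}benzoate | CC[C@H](C)CCCCCCCCCCCCCOC(=O)c1ccccc1O[Si](Br)(C(C)(C)C)C(C)(C)C
F5 | step 1 | 2-[(12-bromododecyl)oxy]tetrahydro-2H-pyran | BrCCCCCCCCCCCCOC1CCCCO1
F6 | step 1 | 2-{[(S)-14-methylhexadecyl]oxy}tetrahydro-2H-pyran (both epimers at the acetal carbon) | CC[C@H](C)CCCCCCCCCCCCCOC1CCCCO1
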